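**Plan** (atoms numbered as in a 1-benzoxepine: O1, C2 (=CHBr), C3/C4 (epoxide), C5 (CH2), C5a (ring-fusion CH), C6 (CMe2), C7 (CHBr), C8, C9, C9a (C(Me)–O); ring A = cyclohexane, ring B = oxepane)
1. Retrosynthesis: C2=CHBr is cut back to a lactone C=O (via the 1,1-dibromide), the epoxide to the C3=C4 ring alkene, that alkene to an allyl/methacrylate pair (ring B by metathesis), C7–Br to an axial C7–OH, and ring A is cut at C9a–C5a together with the side-chain bond C5–C4.
2. Enabling feature: C7 and C5a are 1,3-related across the gem-dimethyl carbon C6 of ring A. An oxygen on C7 can therefore be tied to C5 through a temporary unsaturated δ-lactone (O–C(=O)–C5H=C5aH), which makes C5a a radical acceptor, makes C5 an enolate carbon, and later loses its carbonyl carbon as CO2.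
3. Forward: asymmetric reverse prenylation, acrylate, metathesis to the δ-lactone; the key step closes ring A as a bridged lactone and attaches C4; decarboxylative unmasking; the C7 bromide; ring B by a second metathesis; epoxide; bromomethylidene.
4. Stereochemistry: C7–O from the catalytic asymmetric prenylation; C5a and C9a are relayed from it through the bridged bicycle in the key step; C7 is then inverted twice (oxidation/axial reduction, then SN2 bromide).
5. The epoxide (C3, C4) comes from attack anti to the two axial methyl groups; the E-bromoalkene from removal of the less hindered bromine of the 1,1-dibromide.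

Key step: step 4

Remark: 10 is written as its chelated Z-enol (it equilibrates with the formyl tautomer) and 12 as the five-membered lactol with the anomeric centre undefined; neither choice affects the route.

Step 1
Reactants: 1 5-hydroxypentan-2-one; 2 3-methylbuta-1,2-diene
Product: 4 (5S)-5-hydroxy-6,6-dimethyloct-7-en-2-one, via 4-oxopentanal 3 (not isolated)
Conditions: [Ir(cod)Cl]2 (2.5 mol%), (S)-SEGPHOS (5 mol%), 4-chloro-3-nitrobenzoic acid (10 mol%), Cs2CO3 (20 mol%), 2 (2 equiv), PhMe, 70 °C
Reagents that add atoms: none
Why: Iridium-catalysed transfer-hydrogenative carbonyl reverse prenylation: the catalyst oxidises the primary alcohol to aldehyde 3, passes the hydride to the allene and adds the resulting 1,1-dimethylallyl–iridium through its substituted terminus to 3, so C5 is set by the chiral bisphosphine (the ligand antipode is the one that gives 5S) while the less electrophilic methyl ketone is left alone.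

Step 2
Reactants: 4 (5S)-5-hydroxy-6,6-dimethyloct-7-en-2-one; 5 acryloyl chloride
Product: 6 (4S)-3,3-dimethyl-7-oxooct-1-en-4-yl prop-2-enoate
Conditions: 5 (1.5 equiv), iPr2NEt, DMAP (cat.), CH2Cl2, 0 °C to rt
Reagents that add atoms: none
Why: Esterification of the hindered secondary alcohol by the acid chloride under nucleophilic catalysis; the stereocentre is not involved.

Step 3
Reactants: 6 (4S)-3,3-dimethyl-7-oxooct-1-en-4-yl prop-2-enoate
Product: 7 (6S)-5,5-dimethyl-6-(3-oxobutyl)-5,6-dihydro-2H-pyran-2-one
Conditions: second-generation Hoveyda–Grubbs catalyst (5 mol%), PhMe (0.01 M), 80 °C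
Reagents that add atoms: none
Why: Ring-closing metathesis between the acrylate and the vinyl group on the quaternary carbon, helped by the gem-dimethyl effect, should give the six-membered Z-enoate with loss of ethene; no stereocentre changes.

Step 4
Reactants: 7 (6S)-5,5-dimethyl-6-(3-oxobutyl)-5,6-dihydro-2H-pyran-2-one; 8 2,2,2-trifluoroethyl formate
Product: 10 (1S,4Z,5R,6S)-6-hydroxy-4-(hydroxymethylidene)-6,9,9-trimethyl-2-oxabicyclo[3.3.1]nonan-3-one, via samarium enolate 9 (not isolated)
Conditions: SmI2 (2.2 equiv), HMPA (8 equiv), THF, −78 °C; then 8 (5 equiv), −78 to 0 °C; aq. NH4Cl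
Reagents that add atoms: none
Why: Proposed new method: divalent samarium reduces the methyl ketone to a ketyl that adds 6-exo-trig to the β-carbon of the unsaturated lactone (future C5a), a second electron converts the resulting α-lactone radical into the trivalent-samarium enolate 9, and 9 is C-formylated by 8, so the C9a–C5a bond and the C5–C4 bond arise in one flask; the closest known reaction type is the SmI2 ketyl–olefin cyclisation onto α,β-unsaturated esters with trapping of the samarium enolate by a carbonyl electrophile (aldol), extended here to a bridging closure and to acylation by a formate. The ring closed is ring A, by 6-exo-trig radical attack, and since its tether runs from C6 to C4 of the dihydropyranone it can only form as a chair bridged across the lactone, giving the 2-oxabicyclo[3.3.1]nonane. The new CH centre (future C5a) is thus fixed by the existing C–O stereocentre, because the side chain can reach the β-carbon only on its own face, and the new carbinol centre (future C9a) by a transition state with the small O–Sm group axial and anti to the enoate and the methyl equatorial, which avoids both a 1,3-diaxial clash with the bridge methyl and dipole repulsion, so oxygen ends trans to the new side-chain carbon; the formylated carbon is held as an enol and is not a stereocentre. The step needs C–C bond formation to outrun simple reduction and pinacol coupling, which the intramolecular six-membered closure and HMPA-accelerated electron transfer should secure, and it needs C- over O-formylation, for which the oxophilic samarium counter-ion and the activated formate are chosen (a formate formed on the tertiary alkoxide would be lost on work-up). No proton source is present until 8 has been added, so that the enolate survives.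

Step 5
Reactants: 10 (1S,4Z,5R,6S)-6-hydroxy-4-(hydroxymethylidene)-6,9,9-trimethyl-2-oxabicyclo[3.3.1]nonan-3-one
Product: 12 (3aS,5S,7aS)-4,4,7a-trimethyloctahydro-1-benzofuran-2,5-diol, via formyl acid 11 (not isolated)
Conditions: 2 M HCl, THF, 60 °C
Reagents that add atoms: none
Why: Acid hydrolysis opens the α-formyl lactone to the β-formyl acid 11, which loses CO2 (the classical acid cleavage–decarboxylation of α-acyl lactones), and after the ring flips to the chair with the side chain equatorial the aldehyde should be captured by the tertiary hydroxyl as a trans-fused lactol; the temporary carbonyl carbon is thereby removed and no ring stereocentre is touched.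

Step 6
Reactants: 12 (3aS,5S,7aS)-4,4,7a-trimethyloctahydro-1-benzofuran-2,5-diol
Product: 13 (1S,2S,4S)-1,3,3-trimethyl-2-(prop-2-en-1-yl)cyclohexane-1,4-diol
Conditions: Ph3PCH3Br (4 equiv), KOtBu (4 equiv), THF, 0 to 50 °C
Reagents that add atoms: methyltriphenylphosphonium bromide, C[P+](c1ccccc1)(c1ccccc1)c1ccccc1.[Br-]
Why: Wittig methylenation of the lactol through its open hydroxy aldehyde should turn the masked aldehyde into the allyl group, the excess ylide serving as base for the two hydroxyls.

Step 7
Reactants: 13 (1S,2S,4S)-1,3,3-trimethyl-2-(prop-2-en-1-yl)cyclohexane-1,4-diol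
Product: 14 (3S,4S)-4-hydroxy-2,2,4-trimethyl-3-(prop-2-en-1-yl)cyclohexan-1-one
Conditions: Dess–Martin periodinane, CH2Cl2, rt
Reagents that add atoms: none
Why: Dess–Martin oxidation of the only oxidisable (secondary) hydroxyl gives the ketone and deliberately erases the carbinol stereocentre, whose controlling role ended in step 4.

Step 8
Reactants: 14 (3S,4S)-4-hydroxy-2,2,4-trimethyl-3-(prop-2-en-1-yl)cyclohexan-1-one
Product: 15 (1S,2S,4R)-1,3,3-trimethyl-2-(prop-2-en-1-yl)cyclohexane-1,4-diol
Conditions: LiBH(s-Bu)3, THF, −78 °C; aq. NH4Cl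
Reagents that add atoms: none
Why: Substrate-controlled ketone reduction: the bulky trialkylborohydride should approach the 2,2-dimethylcyclohexanone along the equatorial trajectory, so the new hydroxyl is axial (4R), the epimer needed for inversion.

Step 9
Reactants: 15 (1S,2S,4R)-1,3,3-trimethyl-2-(prop-2-en-1-yl)cyclohexane-1,4-diol; 16 carbon tetrabromide
Product: 17 (1S,2S,4S)-4-bromo-1,3,3-trimethyl-2-(prop-2-en-1-yl)cyclohexan-1-ol
Conditions: 16 (2 equiv), PPh3 (2.2 equiv), CH2Cl2, 0 °C to rt
Reagents that add atoms: none
Why: Appel reaction: the secondary alcohol is activated on phosphorus and displaced by bromide with inversion (SN2), turning the axial alcohol into the equatorial bromide (4S); the tertiary hydroxyl is too hindered to be activated, and the competing channel is E2 toward the ring CH2.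

Step 10
Reactants: 17 (1S,2S,4S)-4-bromo-1,3,3-trimethyl-2-(prop-2-en-1-yl)cyclohexan-1-ol; 18 2-methylprop-2-enoic anhydride
Product: 19 (1S,2S,4S)-4-bromo-1,3,3-trimethyl-2-(prop-2-en-1-yl)cyclohexyl 2-methylprop-2-enoate
Conditions: 18 (3 equiv), Sc(OTf)3 (5 mol%), BHT (trace), MeCN, −20 °C
Reagents that add atoms: none
Why: Lewis-acid-catalysed esterification of the hindered tertiary alcohol with the anhydride at low temperature, where the tertiary carbinol should not ionise; no stereocentre is touched.

Step 11
Reactants: 19 (1S,2S,4S)-4-bromo-1,3,3-trimethyl-2-(prop-2-en-1-yl)cyclohexyl 2-methylprop-2-enoate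
Product: 20 (5aS,7S,9aS)-7-bromo-3,6,6,9a-tetramethyl-5a,6,7,8,9,9a-hexahydro-1-benzoxepin-2(5H)-one
Conditions: second-generation Hoveyda–Grubbs catalyst (10 mol%), PhMe (0.005 M), 90 °C
Reagents that add atoms: none
Why: Ring-closing metathesis of the allyl group with the methacrylate should close the seven-membered unsaturated lactone (ring B) with loss of ethene; the ring alkene is necessarily Z and the trans ring fusion is already fixed.

Step 12
Reactants: 20 (5aS,7S,9aS)-7-bromo-3,6,6,9a-tetramethyl-5a,6,7,8,9,9a-hexahydro-1-benzoxepin-2(5H)-one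
Product: 21 (3R,4R,5aS,7S,9aS)-7-bromo-3,4-epoxy-3,6,6,9a-tetramethyloctahydro-1-benzoxepin-2(3H)-one
Conditions: DMDO (excess, acetone solution), CH2Cl2, rt
Reagents that add atoms: dimethyldioxirane, CC1(C)OO1
Why: Epoxidation of the electron-poor trisubstituted alkene by the neutral dioxirane should occur from the α face, opposite the two axial methyl groups (on C9a and C6) of the trans-fused bicycle, and so sets C3 and C4 (3R,4R) together.

Step 13
Reactants: 21 (3R,4R,5aS,7S,9aS)-7-bromo-3,4-epoxy-3,6,6,9a-tetramethyloctahydro-1-benzoxepin-2(3H)-one; 16 carbon tetrabromide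
Product: 22 (3R,4R,5aS,7S,9aS)-7-bromo-2-(dibromomethylidene)-3,4-epoxy-3,6,6,9a-tetramethyldecahydro-1-benzoxepine
Conditions: 16 (4 equiv), PPh3 (8 equiv), PhMe, 80 °C
Reagents that add atoms: none
Why: Wittig-type dibromomethylenation (Corey–Fuchs reagent Ph3P=CBr2, made in the flask) of the lactone carbonyl, which is activated by its α-oxygen substituent as in the known dihalomethylenation of α-oxygenated lactones; no stereocentre is touched.

Step 14
Reactants: 22 (3R,4R,5aS,7S,9aS)-7-bromo-2-(dibromomethylidene)-3,4-epoxy-3,6,6,9a-tetramethyldecahydro-1-benzoxepine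
Product: 23 (2E,3R,4R,5aS,7S,9aS)-7-bromo-2-(bromomethylidene)-3,4-epoxy-3,6,6,9a-tetramethyldecahydro-1-benzoxepine (CNP0375295.1)
Conditions: Bu3SnH (1.05 equiv), Pd(PPh3)4 (5 mol%), PhMe, rt
Reagents that add atoms: none
Why: Palladium-catalysed hydrogenolysis of a 1,1-dibromoalkene with tributyltin hydride: zerovalent palladium should insert into the less hindered C–Br bond, the one cis to the ring oxygen and remote from the quaternary epoxide carbon, so hydride replaces that bromine and the remaining bromine is trans to oxygen (E).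

**Compound list**
1 | 5-hydroxypentan-2-one | CC(=O)CCCO | starting material
2 | 3-methylbuta-1,2-diene | CC(C)=C=C | starting material
3 | 4-oxopentanal | CC(=O)CCC=O | intermediate
4 | (5S)-5-hydroxy-6,6-dimethyloct-7-en-2-one | CC(=O)CC[C@H](O)C(C)(C)C=C | intermediate
5 | acryloyl chloride | C=CC(Cl)=O | starting material
6 | (4S)-3,3-dimethyl-7-oxooct-1-en-4-yl prop-2-enoate | CC(=O)CC[C@H](OC(=O)C=C)C(C)(C)C=C | intermediate
7 | (6S)-5,5-dimethyl-6-(3-oxobutyl)-5,6-dihydro-2H-pyran-2-one | CC(=O)CC[C@@H]1OC(=O)C=CC1(C)C | intermediate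
8 | 2,2,2-trifluoroethyl formate | O=COCC(F)(F)F | starting material
9 | bis(diiodosamarium) alkoxide–enolate of (1S,5S,6S)-6-hydroxy-6,9,9-trimethyl-2-oxabicyclo[3.3.1]nonan-3-one (trivalent samarium on the tertiary oxygen and on the C3=C4 enolate oxygen) | C[C@]1(O[Sm](I)I)CC[C@@H]2OC(O[Sm](I)I)=C[C@H]1C2(C)C | intermediate
10 | (1S,4Z,5R,6S)-6-hydroxy-4-(hydroxymethylidene)-6,9,9-trimethyl-2-oxabicyclo[3.3.1]nonan-3-one | C[C@]1(O)CC[C@@H]2OC(=O)/C(=C\O)[C@H]1C2(C)C | intermediate
11 | 2-[(1S,2S,5S)-2,5-dihydroxy-2,6,6-trimethylcyclohexyl]-3-oxopropanoic acid | C[C@]1(O)CC[C@H](O)C(C)(C)[C@@H]1C(C=O)C(O)=O | intermediate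
12 | (3aS,5S,7aS)-4,4,7a-trimethyloctahydro-1-benzofuran-2,5-diol | C[C@]12CC[C@H](O)C(C)(C)[C@@H]1CC(O)O2 | intermediate
13 | (1S,2S,4S)-1,3,3-trimethyl-2-(prop-2-en-1-yl)cyclohexane-1,4-diol | C[C@]1(O)CC[C@H](O)C(C)(C)[C@@H]1CC=C | intermediate
14 | (3S,4S)-4-hydroxy-2,2,4-trimethyl-3-(prop-2-en-1-yl)cyclohexan-1-one | C[C@]1(O)CCC(=O)C(C)(C)[C@@H]1CC=C | intermediate
15 | (1S,2S,4R)-1,3,3-trimethyl-2-(prop-2-en-1-yl)cyclohexane-1,4-diol | C[C@]1(O)CC[C@@H](O)C(C)(C)[C@@H]1CC=C | intermediate
16 | carbon tetrabromide | BrC(Br)(Br)Br | starting material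
17 | (1S,2S,4S)-4-bromo-1,3,3-trimethyl-2-(prop-2-en-1-yl)cyclohexan-1-ol | C[C@]1(O)CC[C@H](Br)C(C)(C)[C@@H]1CC=C | intermediate
18 | 2-methylprop-2-enoic anhydride | CC(=C)C(=O)OC(=O)C(C)=C | starting material
19 | (1S,2S,4S)-4-bromo-1,3,3-trimethyl-2-(prop-2-en-1-yl)cyclohexyl 2-methylprop-2-enoate | C[C@]1(OC(=O)C(C)=C)CC[C@H](Br)C(C)(C)[C@@H]1CC=C | intermediate
20 | (5aS,7S,9aS)-7-bromo-3,6,6,9a-tetramethyl-5a,6,7,8,9,9a-hexahydro-1-benzoxepin-2(5H)-one | CC1(C)[C@@H](Br)CC[C@]2(C)OC(=O)C(C)=CC[C@@H]12 | intermediate
21 | (3R,4R,5aS,7S,9aS)-7-bromo-3,4-epoxy-3,6,6,9a-tetramethyloctahydro-1-benzoxepin-2(3H)-one | CC1(C)[C@@H](Br)CC[C@]2(C)OC(=O)[C@]3(C)O[C@@H]3C[C@@H]12 | intermediate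
22 | (3R,4R,5aS,7S,9aS)-7-bromo-2-(dibromomethylidene)-3,4-epoxy-3,6,6,9a-tetramethyldecahydro-1-benzoxepine | CC1(C)[C@@H](Br)CC[C@]2(C)OC(=C(Br)Br)[C@]3(C)O[C@@H]3C[C@@H]12 | intermediate
23 | (2E,3R,4R,5aS,7S,9aS)-7-bromo-2-(bromomethylidene)-3,4-epoxy-3,6,6,9a-tetramethyldecahydro-1-benzoxepine | CC1(C)[C@@H](Br)CC[C@]2(C)O/C(=C/Br)[C@]3(C)O[C@@H]3C[C@@H]12 | target

**Total step count:** 14. **Longest linear sequence:** 14 steps (from 1).

**Steps most likely to fail**

Step 4. The samarium enolate may be quenched or O-formylated before C-formylation, or the enoate may be reduced without C–C bond formation. The fallback makes the two bonds in separate, known operations. From 7, the reductive ketyl–olefin cyclisation with proton quench (SmI2, HMPA, t-BuOH, THF, −78 °C) should give the bridged hydroxy lactone (1S,5S,6S)-6-hydroxy-6,9,9-trimethyl-2-oxabicyclo[3.3.1]nonan-3-one F1. Its dianion (LDA, 2.2 equiv, THF, −78 °C) is then formylated with 8 in a Claisen condensation, which returns to the route at 10.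

Step 13. Olefination of the hindered α-quaternary lactone carbonyl may be slow, and during that time bromophosphonium by-products can open the epoxide. The fallback changes the order so that no epoxide is present during olefination or the palladium step. From 20, dibromomethylenation (16, PPh3, PhMe, 80 °C) should give the dibromodiene (5aS,7S,9aS)-7-bromo-2-(dibromomethylidene)-3,6,6,9a-tetramethyl-2,5,5a,6,7,8,9,9a-octahydro-1-benzoxepine F2. Hydrogenolysis with Bu3SnH and Pd(PPh3)4 should then give the bromodiene (2E,5aS,7S,9aS)-7-bromo-2-(bromomethylidene)-3,6,6,9a-tetramethyl-2,5,5a,6,7,8,9,9a-octahydro-1-benzoxepine F3. Epoxidation of the trisubstituted ring alkene with DMDO from the α face comes back at 23. The selectivity then needed is for the ring alkene over the bromo enol ether, whose nucleophilicity is lowered by bromine.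

Step 9. Elimination toward the ring CH2 or cationic rearrangement may take over from substitution at the axial centre next to the quaternary carbon. The fallback replaces activation on phosphorus by an isolated sulfonate and a free bromide. From 15, Tf2O with 2,6-di-tert-butyl-4-methylpyridine (CH2Cl2, −78 °C) should give the axial triflate (1R,3S,4S)-4-hydroxy-2,2,4-trimethyl-3-(prop-2-en-1-yl)cyclohexyl trifluoromethanesulfonate F4. Displacement with Bu4NBr in toluene at low temperature, with inversion, comes back at 17.

**Further compounds**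
F1 | step 4 | (1S,5S,6S)-6-hydroxy-6,9,9-trimethyl-2-oxabicyclo[3.3.1]nonan-3-one | C[C@]1(O)CC[C@@H]2OC(=O)C[C@H]1C2(C)C
F2 | step 13 | (5aS,7S,9aS)-7-bromo-2-(dibromomethylidene)-3,6,6,9a-tetramethyl-2,5,5a,6,7,8,9,9a-octahydro-1-benzoxepine | CC1(C)[C@@H](Br)CC[C@]2(C)OC(=C(Br)Br)C(C)=CC[C@@H]12
F3 | step 13 | (2E,5aS,7S,9aS)-7-bromo-2-(bromomethylidene)-3,6,6,9a-tetramethyl-2,5,5a,6,7,8,9,9a-octahydro-1-benzoxepine | CC1(C)[C@@H](Br)CC[C@]2(C)O/C(=C/Br)C(C)=CC[C@@H]12
F4 | step 9 | (1R,3S,4S)-4-hydroxy-2,2,4-trimethyl-3-(prop-2-en-1-yl)cyclohexyl trifluoromethanesulfonate | C[C@]1(O)CC[C@@H](OS(=O)(=O)C(F)(F)F)C(C)(C)[C@@H]1CC=C
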